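**Assumptions**
- The target is the trans-(2S,3S)-2-aryl-3-(hydroxymethyl)-1,4-benzodioxane, read from the SMILES. C2 carries the syringyl ring and is bonded to the ring oxygen meta to the propenol chain. C3 carries CH2OH and is bonded to the ring oxygen para to the chain, next to the 5-OMe.
- In step 5, the less hindered and less acidic meta-OH of catechol 9 adds to Cβ. The para-OH, which is more acidic because it is conjugated to the acrylate, then closes onto Cα by SN2.
- The (R)-diarylprolinol silyl ether shields one face of the (E)-s-trans iminium, and the phenol attacks the opposite face. I take this face model from standard iminium behaviour.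

## Retrosynthetic overview
- The target comes from a global DIBAL reduction of a trans-2-aryl-3-formyl-1,4-benzodioxane. That intermediate carries an ethyl acrylate on the benzo ring and a pivaloate-protected syringyl OH.
- The only ring, the dioxane, forms in one organocatalytic domino step. An iminium oxa-Michael addition of a catechol OH to an α-bromo-sinapaldehyde sets C2. The second OH then displaces the α-bromide in a 6-exo SN2 closure and gives the trans C3 centre.
- The α-bromoenal comes from syringaldehyde by pivaloylation, Wittig olefination and α-bromination. The catechol acrylate comes from 5-hydroxyvanillin by Wittig olefination.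

## Route

**Step 1**
Reactants: 1 syringaldehyde (4-hydroxy-3,5-dimethoxybenzaldehyde); 2 pivaloyl chloride
Product: 3 4-formyl-2,6-dimethoxyphenyl pivalate
Conditions: 2 (1.2 equiv), Et3N, DMAP (cat.), CH2Cl2, 0 °C → rt
Reagents that add atoms: pivaloyl chloride, CC(C)(C)C(=O)Cl (reactant 2)
Why: O-acylation of the phenol gives a hindered, base-stable protecting group that survives the later phenoxide chemistry and is removed by DIBAL at the end.

**Step 2**
Reactants: 3; 4 (formylmethylene)triphenylphosphorane
Product: 5 2,6-dimethoxy-4-[(E)-3-oxoprop-1-enyl]phenyl pivalate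
Conditions: 4 (1.3 equiv), toluene, 80 °C
Reagents that add atoms: 4, O=CC=P(c1ccccc1)(c1ccccc1)c1ccccc1 (reactant 4)
Why: Wittig olefination with a stabilized ylide is E-selective and stops at the enal.

**Step 3**
Reactants: 5
Product: 6 4-[(Z)-2-bromo-3-oxoprop-1-enyl]-2,6-dimethoxyphenyl pivalate (aryl and CHO trans)
Conditions: Br2, CH2Cl2, 0 °C; then Et3N, 0 → 23 °C
Reagents that add atoms: bromine, BrBr
Why: Br2 adds across the enal C=C and Et3N eliminates HBr, the standard α-bromination of cinnamaldehydes, which keeps the aryl/CHO trans geometry (Z by CIP because Br outranks CHO).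

**Step 4**
Reactants: 7 5-hydroxyvanillin (3,4-dihydroxy-5-methoxybenzaldehyde); 8 ethyl (triphenylphosphoranylidene)acetate
Product: 9 ethyl (E)-3-(3,4-dihydroxy-5-methoxyphenyl)acrylate
Conditions: 8 (1.2 equiv), toluene, 80 °C
Reagents that add atoms: 8, CCOC(=O)C=P(c1ccccc1)(c1ccccc1)c1ccccc1 (reactant 8)
Why: Wittig olefination of an aryl aldehyde with a stabilized ylide is E-selective and tolerates free phenols. The acrylate also makes the para-OH more acidic than the meta-OH.

**Step 5**
Reactants: 6; 9; 10 (R)-α,α-diphenylprolinol trimethylsilyl ether (catalyst)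
Product: 11 ethyl (E)-3-[(2S,3R)-3-formyl-5-methoxy-2-(3,5-dimethoxy-4-pivaloyloxyphenyl)-2,3-dihydro-1,4-benzodioxin-7-yl]acrylate (trans-2,3; the 3-descriptor is R here only because CHO outranks C2)
Conditions: 9 (1.0 equiv), 6 (1.2 equiv), 10 (20 mol %), 2,6-lutidine (2.0 equiv), toluene, 0 °C → rt, 48 h, Ar
Reagents that add atoms: none
Why: Proposed new method: catalyst 10 condenses with bromoenal 6 to give an (E)-s-trans β-aryl iminium whose bulky diarylsilyloxymethyl group shields one face. The meta-phenol of 9 adds to the open face, which is Re for a simple cinnamyl iminium and Si here because Br raises the priority of Cα. This oxa-Michael addition sets C2 as S and gives an α-bromo enamine. Protonation gives an α-bromo iminium that epimerizes through the enamine. The adjacent para-phenoxide then displaces bromide in a 6-exo-tet SN2. Closure to the trans isomer is faster and thermodynamically preferred, and the C3 aldehyde stays epimerizable, so C3 ends up trans to the aryl group. The closest known reactions are diarylprolinol-catalysed Michael/alkylation cascades of α-bromoenals (cyclopropanation, dihydrofuran formation) and intramolecular iminium oxa-Michael additions that make chromans. The new aspects are that a catechol acts as a 1,2-dioxygen bis-nucleophile toward an α-bromoenal and that the product is a 2,3-trans-1,4-benzodioxane.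

**Step 6**
Reactants: 11
Product: 12 target, (E)-3-[(2S,3S)-2-(4-hydroxy-3,5-dimethoxyphenyl)-3-(hydroxymethyl)-5-methoxy-2,3-dihydro-1,4-benzodioxin-7-yl]prop-2-en-1-ol
Conditions: DIBAL-H (8 equiv), CH2Cl2, −78 → 0 °C, 3 h; then Rochelle salt work-up
Reagents that add atoms: none
Why: DIBAL reduces the C3 aldehyde to CH2OH, takes the cinnamate ester to the E-allylic alcohol by 1,2-reduction with the alkene retained, and cleaves the aryl pivalate to the free syringyl phenol. This consumes 5 hydride equivalents. The aryl ether C–O bonds and both stereocentres are untouched, and C3 is no longer epimerizable once it bears CH2OH.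

## Consistency checks
- The target is C21H24O8. Intermediate 11 is C28H32O10. Step 6 adds 10 H (5 hydride plus 5 proton equivalents) and releases EtOH and neopentanol: C28H32O10 + 10 H = C21H24O8 + C2H6O + C5H12O.
- Step 5: 6 (C16H19BrO5) + 9 (C12H14O5) − HBr = 11 (C28H32O10).
- Ring size, the 5-OMe position, the C7 propenol side chain and the trans-(2S,3S) geometry in 12 match the target SMILES.
- The only stereocentres are C2, set in the oxa-Michael addition, and C3, set in the SN2 closure and epimerization. Step 6 does not touch either.

## Compound list
1 | syringaldehyde | COc1cc(C=O)cc(OC)c1O | starting material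
2 | pivaloyl chloride | CC(C)(C)C(=O)Cl | starting material
3 | 4-formyl-2,6-dimethoxyphenyl pivalate | COc1cc(C=O)cc(OC)c1OC(=O)C(C)(C)C | intermediate
4 | (triphenylphosphoranylidene)acetaldehyde | O=CC=P(c1ccccc1)(c1ccccc1)c1ccccc1 | starting material
5 | 2,6-dimethoxy-4-[(E)-3-oxoprop-1-enyl]phenyl pivalate | COc1cc(/C=C/C=O)cc(OC)c1OC(=O)C(C)(C)C | intermediate
6 | 4-[(Z)-2-bromo-3-oxoprop-1-enyl]-2,6-dimethoxyphenyl pivalate | O=C/C(Br)=C/c1cc(OC)c(OC(=O)C(C)(C)C)c(OC)c1 | intermediate
7 | 5-hydroxyvanillin | COc1cc(C=O)cc(O)c1O | starting material
8 | ethyl (triphenylphosphoranylidene)acetate | CCOC(=O)C=P(c1ccccc1)(c1ccccc1)c1ccccc1 | starting material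
9 | ethyl (E)-3-(3,4-dihydroxy-5-methoxyphenyl)acrylate | CCOC(=O)/C=C/c1cc(O)c(O)c(OC)c1 | intermediate
10 | (R)-α,α-diphenylprolinol trimethylsilyl ether | C[Si](C)(C)OC(c1ccccc1)(c1ccccc1)[C@H]1CCCN1 | starting material
11 | ethyl (E)-3-[(2S,3R)-3-formyl-5-methoxy-2-(3,5-dimethoxy-4-pivaloyloxyphenyl)-2,3-dihydro-1,4-benzodioxin-7-yl]acrylate | COc1cc([C@@H]2Oc3cc(/C=C/C(=O)OCC)cc(OC)c3O[C@H]2C=O)cc(OC)c1OC(=O)C(C)(C)C | intermediate
12 | (E)-3-[(2S,3S)-2-(4-hydroxy-3,5-dimethoxyphenyl)-3-(hydroxymethyl)-5-methoxy-2,3-dihydro-1,4-benzodioxin-7-yl]prop-2-en-1-ol | COc1cc([C@@H]2Oc3cc(/C=C/CO)cc(OC)c3O[C@H]2CO)cc(OC)c1O | target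

## Step count
- Total steps: 6.
- Longest linear sequence: 5 steps (1 → 3 → 5 → 6 → 11 → 12, via steps 1, 2, 3, 5 and 6).

## Three steps most likely to fail
1. **Step 5 (the proposed new domino).** Risks are a racemic background oxa-Michael addition, retro-oxa-Michael erosion of ee, the wrong catechol regiochemistry, and low iminium electrophilicity with the electron-rich syringyl β-aryl group.
   - Fallback (known chemistry): drop the organocatalytic domino and use the biomimetic Ag2O-mediated oxidative coupling of catechol 9 with sinapyl alcohol (phenol free). This gives the racemic trans-benzodioxane with the required 8-O-4′ regiochemistry. Separate the regioisomers, resolve the enantiomers by preparative chiral HPLC to obtain the (2S,3S) isomer, and reduce the acrylate ester with DIBAL to give 12.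
2. **Step 3 (α-bromination).** Risks are bromination of the electron-rich ring and over-bromination.
   - Fallback: carry the bromine in a phosphonate instead. Use 4-O-TBS syringaldehyde in place of 3 and do an HWE reaction with ethyl 2-bromo-2-(diethoxyphosphoryl)acetate. Reduce the ester to the allylic alcohol with DIBAL, with the TBS group intact, and oxidize with MnO2 to the TBS-protected α-bromoenal. Carry this through steps 5 and 6, then remove TBS with TBAF/AcOH.
3. **Step 6 (global DIBAL).** The hindered aryl pivalate may cleave sluggishly, or the acrylate may over-reduce.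
   - Fallback: change the protecting-group strategy. Re-run the route with a 4-O-TBS syringyl unit, do the DIBAL reduction with the silyl ether intact, then remove the TBS group with TBAF/AcOH.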